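**Plan**

- Retrosynthesis: after the 3‑O‑prenyl ether and the two MOM ethers, the pyranone (ring C) is cut at C3–C4, an acyloin-type bond between the A‑ring formyl carbon and a C3 carbonyl. The next cut is O1–C2, giving a phenol and a 3‑aryl glycidic ester.
- Enabling feature: in ring C, C4 (ketone) and C3 (enolic C–O) are adjacent carbons at carbonyl oxidation level, i.e. an oxidised α‑ketol. Both can therefore enter as electrophilic carbonyl carbons, one of them inverted by a carbene.
- Choice of acceptor: C3 is brought in as the ketone of an α‑keto ester, not as a formyl group. A carbene would convert an α‑aryloxy aldehyde into a Breslow intermediate that expels the phenoxide; a ketone cannot become a donor. The ester is later lost as CO2.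
- Forward order: ring A (salicylaldehyde 4) and the B‑ring glycidate 9 are made separately and joined at O1–C2. Ring C is then closed at C3–C4, followed by decarboxylation, oxidation to the flavonol, 3‑O‑prenylation and MOM removal.
- Stereochemistry: C2 and C3 are transient, uncontrolled, racemic centres that disappear at the flavonol stage.

Key step: step 8

Remark: the target has no stereocentre and no stereogenic double bond, so the structure given is one achiral compound. "Prenyl" means 3‑methylbut‑2‑en‑1‑yl throughout.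

**Route**

Step 1
Reactants: 1 2,4,6‑trihydroxybenzaldehyde
Product: 2 2‑hydroxy‑4,6‑bis(methoxymethoxy)benzaldehyde
Conditions: MOMCl (2.2 equiv), iPr2NEt, CH2Cl2, 0 °C → rt
Reagents that add atoms: chloromethyl methyl ether, COCCl
Why: Base-mediated O‑alkylation (acetal ether formation) should take the para hydroxyl and one ortho hydroxyl, because the remaining ortho hydroxyl is held in a hydrogen bond to the formyl group and is the least nucleophilic.

Step 2
Reactants: 2 2‑hydroxy‑4,6‑bis(methoxymethoxy)benzaldehyde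
Product: 3 3‑bromo‑2‑hydroxy‑4,6‑bis(methoxymethoxy)benzaldehyde
Conditions: NBS (1.05 equiv), iPr2NH (cat.), CH2Cl2, −20 → 0 °C
Reagents that add atoms: N‑bromosuccinimide, O=C1CCC(=O)N1Br
Why: Amine-catalysed electrophilic aromatic bromination of a phenol is ortho-directed, and C3 is the only free position ortho to the chelated hydroxyl, as in the known 3‑halogenation of 2‑hydroxy‑4,6‑dialkoxyaryl carbonyl compounds.

Step 3
Reactants: 3 3‑bromo‑2‑hydroxy‑4,6‑bis(methoxymethoxy)benzaldehyde
Product: 4 2‑hydroxy‑3‑methoxy‑4,6‑bis(methoxymethoxy)benzaldehyde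
Conditions: NaOMe (25% in MeOH, 6 equiv), CuBr (0.3 equiv), DMF, 100 °C; aq. NH4Cl
Reagents that add atoms: sodium methoxide, C[O-].[Na+]
Why: Ullmann-type copper(I)-catalysed methoxylation of an aryl bromide ortho to a phenoxide is well established for bromo-hydroxybenzaldehydes; the phenoxide shields the formyl group and the MOM acetals are stable to base.

Step 4
Reactants: 5 4‑hydroxybenzaldehyde; 6 prenyl bromide
Product: 7 4‑(prenyloxy)benzaldehyde
Conditions: K2CO3, acetone, reflux
Reagents that add atoms: none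
Why: Williamson ether synthesis of a phenoxide with a primary allylic bromide.

Step 5
Reactants: 7 4‑(prenyloxy)benzaldehyde; 8 methyl chloroacetate
Product: 9 methyl 3‑[4‑(prenyloxy)phenyl]oxirane‑2‑carboxylate (racemic, mainly trans)
Conditions: NaOMe (1.5 equiv), MeOH, −10 °C → rt; neutral work-up, used without delay
Reagents that add atoms: none
Why: Darzens glycidic ester condensation of a 4‑alkoxybenzaldehyde; the relative configuration is inconsequential because both epoxide carbons lose their stereochemistry later.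

Step 6
Reactants: 4 2‑hydroxy‑3‑methoxy‑4,6‑bis(methoxymethoxy)benzaldehyde; 9 methyl 3‑[4‑(prenyloxy)phenyl]oxirane‑2‑carboxylate
Product: 10 methyl 3‑[2‑formyl‑6‑methoxy‑3,5‑bis(methoxymethoxy)phenoxy]‑2‑hydroxy‑3‑[4‑(prenyloxy)phenyl]propanoate (racemic, diastereomer mixture)
Conditions: Cs2CO3 (0.3 equiv), DMF, 60 °C
Reagents that add atoms: none
Why: SN2 ring opening of a 3‑aryl glycidic ester by phenoxide should occur at the benzylic C3, the site taken by amine, azide and thiol nucleophiles and further loosened by the 4‑alkoxyphenyl group; this forms the O1–C2 ether, and the acidic chelated phenol turns over catalytic carbonate.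

Step 7
Reactants: 10 methyl 3‑[2‑formyl‑6‑methoxy‑3,5‑bis(methoxymethoxy)phenoxy]‑2‑hydroxy‑3‑[4‑(prenyloxy)phenyl]propanoate
Product: 11 methyl 3‑[2‑formyl‑6‑methoxy‑3,5‑bis(methoxymethoxy)phenoxy]‑2‑oxo‑3‑[4‑(prenyloxy)phenyl]propanoate (racemic)
Conditions: Dess–Martin periodinane (1.3 equiv), pyridine, CH2Cl2, 0 °C → rt; used directly
Reagents that add atoms: none
Why: Dess–Martin oxidation of an α‑hydroxy ester to the α‑keto ester is routine and should leave the aryl aldehyde, the MOM acetals and the prenyl alkene untouched.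

Step 8
Reactants: 11 methyl 3‑[2‑formyl‑6‑methoxy‑3,5‑bis(methoxymethoxy)phenoxy]‑2‑oxo‑3‑[4‑(prenyloxy)phenyl]propanoate
Product: 12 methyl 3‑hydroxy‑8‑methoxy‑5,7‑bis(methoxymethoxy)‑4‑oxo‑2‑[4‑(prenyloxy)phenyl]chromane‑3‑carboxylate (racemic, diastereomer mixture)
Conditions: 2‑(pentafluorophenyl)‑6,7‑dihydro‑5H‑pyrrolo[2,1‑c][1,2,4]triazol‑2‑ium tetrafluoroborate (20 mol%), iPr2NEt (20 mol%), 4 Å MS, CH2Cl2 (0.05 M), 40 °C, Ar
Reagents that add atoms: none
Why: The carbene released from the triazolium salt adds to the only formyl group (the A‑ring aldehyde), proton transfer gives the Breslow enaminol, and this acyl-anion equivalent attacks the ester-activated ketone of the tether before the catalyst is expelled, forming C3–C4 as an α‑ketol. The closest known reaction type is the carbene-catalysed intramolecular crossed aldehyde–ketone benzoin that gives 3‑hydroxychroman‑4‑ones (2‑aryl members included), together with the aldehyde/α‑keto ester cross-benzoin. The pyranone ring closes in 6‑exo‑trig mode. The new C3 centre is not controlled and need not be: it forms as a mixture relative to the base-labile C2 centre, and both vanish in step 10. The step needs the A‑ring aldehyde to be the sole donor and 1,2‑addition to outrun enolate chemistry; the first is secured because the partner carbonyl carries no hydrogen and cannot become a Breslow intermediate (an α‑aryloxy aldehyde in its place would, and would then eject the phenoxide), the second by the ester, which makes the ketone strongly electrophilic, and by using only catalytic weak base.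

Step 9
Reactants: 12 methyl 3‑hydroxy‑8‑methoxy‑5,7‑bis(methoxymethoxy)‑4‑oxo‑2‑[4‑(prenyloxy)phenyl]chromane‑3‑carboxylate
Product: 14 3‑hydroxy‑8‑methoxy‑5,7‑bis(methoxymethoxy)‑2‑[4‑(prenyloxy)phenyl]chroman‑4‑one (racemic cis/trans mixture), via β‑keto acid 13 (not isolated)
Conditions: LiOH·H2O (2.5 equiv), THF–H2O 3:1, 0 °C → rt; then AcOH to pH 5, 40 °C, Ar
Reagents that add atoms: none
Why: Ester saponification followed by β‑keto acid decarboxylation should release CO2 through the enediol, which ketonises to the aryl-conjugated α‑ketol; during the basic stage C3 is quaternary, so the ring cannot open by retro-oxa-Michael reaction.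

Step 10
Reactants: 14 3‑hydroxy‑8‑methoxy‑5,7‑bis(methoxymethoxy)‑2‑[4‑(prenyloxy)phenyl]chroman‑4‑one
Product: 16 3‑hydroxy‑8‑methoxy‑5,7‑bis(methoxymethoxy)‑2‑[4‑(prenyloxy)phenyl]‑4H‑chromen‑4‑one, via chromane‑3,4‑dione 15 (not isolated)
Conditions: Dess–Martin periodinane (1.2 equiv), pyridine, CH2Cl2, 0 °C
Reagents that add atoms: none
Why: Dess–Martin oxidation of an α‑hydroxy ketone gives the 1,2‑dione, which should enolise at once towards C2 to the aromatic 3‑hydroxy‑4‑pyranone, removing both stereocentres; a 4‑hydroxy‑3‑one isomer would give the same dione.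

Step 11
Reactants: 16 3‑hydroxy‑8‑methoxy‑5,7‑bis(methoxymethoxy)‑2‑[4‑(prenyloxy)phenyl]‑4H‑chromen‑4‑one; 6 prenyl bromide
Product: 17 8‑methoxy‑5,7‑bis(methoxymethoxy)‑3‑(prenyloxy)‑2‑[4‑(prenyloxy)phenyl]‑4H‑chromen‑4‑one
Conditions: K2CO3 (2 equiv), acetone, 50 °C
Reagents that add atoms: none
Why: Williamson O‑alkylation of the flavonol 3‑hydroxyl, the only free hydroxyl in the molecule, is standard flavonol chemistry.

Step 12
Reactants: 17 8‑methoxy‑5,7‑bis(methoxymethoxy)‑3‑(prenyloxy)‑2‑[4‑(prenyloxy)phenyl]‑4H‑chromen‑4‑one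
Product: 18 5,7‑dihydroxy‑8‑methoxy‑3‑(prenyloxy)‑2‑[4‑(prenyloxy)phenyl]‑4H‑chromen‑4‑one
Conditions: HCl (1.25 M in MeOH)–THF 1:1, 30 °C, stopped at full conversion
Reagents that add atoms: none
Why: Acid-catalysed transacetalisation in methanol removes both MOM groups (the 5‑O acetal peri to the carbonyl goes first) and traps formaldehyde as methylal; dilute anhydrous acid near room temperature is expected to be too mild to ionise the prenyl ethers.

**Compound list**

1 | 2,4,6‑trihydroxybenzaldehyde | O=Cc1c(O)cc(O)cc1O | starting material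
2 | 2‑hydroxy‑4,6‑bis(methoxymethoxy)benzaldehyde | O=Cc1c(O)cc(OCOC)cc1OCOC | intermediate
3 | 3‑bromo‑2‑hydroxy‑4,6‑bis(methoxymethoxy)benzaldehyde | O=Cc1c(O)c(Br)c(OCOC)cc1OCOC | intermediate
4 | 2‑hydroxy‑3‑methoxy‑4,6‑bis(methoxymethoxy)benzaldehyde | O=Cc1c(O)c(OC)c(OCOC)cc1OCOC | intermediate
5 | 4‑hydroxybenzaldehyde | O=Cc1ccc(O)cc1 | starting material
6 | prenyl bromide (1‑bromo‑3‑methylbut‑2‑ene) | CC(C)=CCBr | starting material
7 | 4‑(prenyloxy)benzaldehyde | O=Cc1ccc(OCC=C(C)C)cc1 | intermediate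
8 | methyl chloroacetate | COC(=O)CCl | starting material
9 | methyl 3‑[4‑(prenyloxy)phenyl]oxirane‑2‑carboxylate (racemic, mainly trans, relative configuration not needed) | COC(=O)C1OC1c1ccc(OCC=C(C)C)cc1 | intermediate
10 | methyl 3‑[2‑formyl‑6‑methoxy‑3,5‑bis(methoxymethoxy)phenoxy]‑2‑hydroxy‑3‑[4‑(prenyloxy)phenyl]propanoate (racemic, both centres uncontrolled) | COC(=O)C(O)C(Oc1c(OC)c(OCOC)cc(OCOC)c1C=O)c1ccc(OCC=C(C)C)cc1 | intermediate
11 | methyl 3‑[2‑formyl‑6‑methoxy‑3,5‑bis(methoxymethoxy)phenoxy]‑2‑oxo‑3‑[4‑(prenyloxy)phenyl]propanoate (racemic) | COC(=O)C(=O)C(Oc1c(OC)c(OCOC)cc(OCOC)c1C=O)c1ccc(OCC=C(C)C)cc1 | intermediate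
12 | methyl 3‑hydroxy‑8‑methoxy‑5,7‑bis(methoxymethoxy)‑4‑oxo‑2‑[4‑(prenyloxy)phenyl]chromane‑3‑carboxylate (racemic, C2/C3 diastereomer mixture) | COC(=O)C1(O)C(c2ccc(OCC=C(C)C)cc2)Oc2c(OC)c(OCOC)cc(OCOC)c2C1=O | intermediate
13 | 3‑hydroxy‑8‑methoxy‑5,7‑bis(methoxymethoxy)‑4‑oxo‑2‑[4‑(prenyloxy)phenyl]chromane‑3‑carboxylic acid (racemic, diastereomer mixture, not isolated) | OC(=O)C1(O)C(c2ccc(OCC=C(C)C)cc2)Oc2c(OC)c(OCOC)cc(OCOC)c2C1=O | intermediate
14 | 3‑hydroxy‑8‑methoxy‑5,7‑bis(methoxymethoxy)‑2‑[4‑(prenyloxy)phenyl]chroman‑4‑one (racemic, cis/trans mixture) | OC1C(c2ccc(OCC=C(C)C)cc2)Oc2c(OC)c(OCOC)cc(OCOC)c2C1=O | intermediate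
15 | 8‑methoxy‑5,7‑bis(methoxymethoxy)‑2‑[4‑(prenyloxy)phenyl]chromane‑3,4‑dione (racemic, not isolated) | O=C1C(=O)c2c(OCOC)cc(OCOC)c(OC)c2OC1c1ccc(OCC=C(C)C)cc1 | intermediate
16 | 3‑hydroxy‑8‑methoxy‑5,7‑bis(methoxymethoxy)‑2‑[4‑(prenyloxy)phenyl]‑4H‑chromen‑4‑one | COc1c(OCOC)cc(OCOC)c2c(=O)c(O)c(-c3ccc(OCC=C(C)C)cc3)oc12 | intermediate
17 | 8‑methoxy‑5,7‑bis(methoxymethoxy)‑3‑(prenyloxy)‑2‑[4‑(prenyloxy)phenyl]‑4H‑chromen‑4‑one | COc1c(OCOC)cc(OCOC)c2c(=O)c(OCC=C(C)C)c(-c3ccc(OCC=C(C)C)cc3)oc12 | intermediate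
18 | 5,7‑dihydroxy‑8‑methoxy‑3,4'‑diprenyloxyflavone (achiral) | COc1c(O)cc(O)c2c(=O)c(OCC=C(C)C)c(-c3ccc(OCC=C(C)C)cc3)oc12 | target

**Step count**

Total: 12 steps. Longest linear sequence: 10 steps (1 → 2 → 3 → 4 → 10 → 11 → 12 → 14 → 16 → 17 → 18).

**Steps most likely to fail**

Step 8. Acyl-anion formation may be slow at an aldehyde that is flanked by two oxygen substituents and is electron-rich. Meanwhile the enolised keto ester can undergo base-driven aldol closure onto the formyl group (five-membered ring) followed by lactonisation. The fallback gives up the umpolung closure and builds ring C by oxidative chalcone cyclisation. It sets out from aldehyde 4: addition of MeMgBr (2.5 equiv, THF, −20 °C) would give 1‑[2‑hydroxy‑3‑methoxy‑4,6‑bis(methoxymethoxy)phenyl]ethanol F1, which MnO2 (CH2Cl2) would oxidise to 1‑[2‑hydroxy‑3‑methoxy‑4,6‑bis(methoxymethoxy)phenyl]ethanone F2. Claisen–Schmidt condensation with aldehyde 7 (KOH, EtOH) would give the chalcone (E)‑1‑[2‑hydroxy‑3‑methoxy‑4,6‑bis(methoxymethoxy)phenyl]‑3‑[4‑(prenyloxy)phenyl]prop‑2‑en‑1‑one F3. Algar–Flynn–Oyamada oxidation (H2O2, NaOH, MeOH–THF, 0 °C) would then pass through dihydroflavonol 14 in the flask and come back to the route at flavonol 16.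

Step 6. The hindered, hydrogen-bonded phenoxide may open the epoxide sluggishly or without regiocontrol, while the glycidate isomerises to the aryl pyruvate. The fallback separates ring opening from ether formation. It sets out from glycidate 9: hydrolytic opening at the benzylic carbon (H2O–THF, cat. HClO4, 0 °C) would give methyl 2,3‑dihydroxy‑3‑[4‑(prenyloxy)phenyl]propanoate F4. Mitsunobu etherification with phenol 4 (PPh3, DIAD, THF, 0 °C), which on 2,3‑dihydroxy esters engages the β (here benzylic) hydroxyl, would come back to the route at hydroxy ester 10.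

Step 3. The C–O coupling may stall or the bromine may be lost reductively at a bromide flanked by two oxygen substituents. The fallback introduces the extra oxygen by a Baeyer–Villiger sequence instead of C–Br substitution. It sets out from aldehyde 2: benzylation (BnBr, K2CO3, DMF) would give 2‑(benzyloxy)‑4,6‑bis(methoxymethoxy)benzaldehyde F5, and mCPBA (CH2Cl2) would give 2‑(benzyloxy)‑4,6‑bis(methoxymethoxy)phenyl formate F6. Methanolysis (K2CO3, MeOH) would give 2‑(benzyloxy)‑4,6‑bis(methoxymethoxy)phenol F7, and methylation (MeI, K2CO3, acetone) would give 1‑(benzyloxy)‑2‑methoxy‑3,5‑bis(methoxymethoxy)benzene F8. Hydrogenolysis (H2, Pd/C, EtOAc) would give 2‑methoxy‑3,5‑bis(methoxymethoxy)phenol F9, and magnesium-mediated ortho-formylation (MgCl2, Et3N, paraformaldehyde, MeCN, reflux) would come back to the route at salicylaldehyde 4.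

**Further compounds**

F1 | step 8 | 1‑[2‑hydroxy‑3‑methoxy‑4,6‑bis(methoxymethoxy)phenyl]ethanol (racemic) | CC(O)c1c(O)c(OC)c(OCOC)cc1OCOC
F2 | step 8 | 1‑[2‑hydroxy‑3‑methoxy‑4,6‑bis(methoxymethoxy)phenyl]ethanone | CC(=O)c1c(O)c(OC)c(OCOC)cc1OCOC
F3 | step 8 | (E)‑1‑[2‑hydroxy‑3‑methoxy‑4,6‑bis(methoxymethoxy)phenyl]‑3‑[4‑(prenyloxy)phenyl]prop‑2‑en‑1‑one | COCOc1cc(OCOC)c(OC)c(O)c1C(=O)/C=C/c1ccc(OCC=C(C)C)cc1
F4 | step 6 | methyl 2,3‑dihydroxy‑3‑[4‑(prenyloxy)phenyl]propanoate (racemic) | COC(=O)C(O)C(O)c1ccc(OCC=C(C)C)cc1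
F5 | step 3 | 2‑(benzyloxy)‑4,6‑bis(methoxymethoxy)benzaldehyde | O=Cc1c(OCc2ccccc2)cc(OCOC)cc1OCOC
F6 | step 3 | 2‑(benzyloxy)‑4,6‑bis(methoxymethoxy)phenyl formate | O=COc1c(OCc2ccccc2)cc(OCOC)cc1OCOC
F7 | step 3 | 2‑(benzyloxy)‑4,6‑bis(methoxymethoxy)phenol | Oc1c(OCc2ccccc2)cc(OCOC)cc1OCOC
F8 | step 3 | 1‑(benzyloxy)‑2‑methoxy‑3,5‑bis(methoxymethoxy)benzene | COc1c(OCc2ccccc2)cc(OCOC)cc1OCOC
F9 | step 3 | 2‑methoxy‑3,5‑bis(methoxymethoxy)phenol | COc1c(O)cc(OCOC)cc1OCOC
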